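(The numbers are assumed, and the outcome is calculated.)

In a one-step world each incoming ligand makes one complex with one exchanged, and these charges give 70.0% of the starting complex. Here a second exchange competes for the same ligand.

    complex with one exchanged + incoming ligand → leaving ligand + complex with two exchanged (k1 = 23 /M/s)
    crystals ⇌ complex with one exchanged, rate k2*(cs2 - [complex with one exchanged]) while solid is left; crystals form when [complex with one exchanged] > cs2 (cs2 = 2.0 mM, k2 = 1.1 /s)
    starting complex + incoming ligand → leaving ligand + complex with one exchanged (k3 = 5.2 /M/s)

| setting | east | north-east | north | south-west |
|---|---|---|---|---|
| starting complex | 0.050 M (fed, over 3.0 min) | 0.050 M (in portions, 3, over 3.0 min) | 0.050 M | 0.050 M |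
| incoming ligand | 0.0350 M | 0.0350 M | 0.0350 M | 0.0350 M (fed, over 3.0 min) |
| leaving ligand | 0.0500 M | 0.0500 M | 0.0500 M | 0.0500 M |
| time | 8.0 min | 8.0 min | 8.0 min | 8.0 min |
| remark | all else is in the flask from the start; the feed brings no volume worth counting | first portion at the start, last at 3.0 min | everything together at the start | all else is in the flask from the start; the feed brings no volume worth counting |

- for complex with one exchanged the crystals are counted in
- as a solid, counted per litre of solution: crystals
- run time (east): 8.0 min

- the flask with the highest amount of complex with one exchanged, in percent of the starting complex charged ("all alike" if they lie within 1.5 percentage points) (east / north-east / north / south-west / all alike)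
- final complex with one exchanged, as a percentage of the starting complex charged, in east
- final complex with one exchanged, as a percentage of the starting complex charged, in north-east
- final complex with one exchanged, as a percentage of the starting complex charged, in north
- final complex with one exchanged, as a percentage of the starting complex charged, in south-west

My own reckoning compares lifetimes. Both steps use the incoming ligand, so its level cancels: dissolved complex with one exchanged is consumed 4.42 times as fast per molecule as starting complex, a selectivity factor. At its solubility, the dissolved form is therefore used as fast as it is made when starting complex stands at 8.85 mM, the crossing level, which is the solubility times that ratio. With the dissolved form at solubility and starting complex above this level, more is made than consumed, and the excess goes to crystals. While the solution stays at solubility, the share of consumed starting complex that goes on to two exchanged is the crossing level over the present starting complex. Summed over a run held at solubility, complex with two exchanged equals the crossing level times the logarithm of charge over remainder.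

North and south-west both hold a charge above the crossing level, yet they should differ. In north, the charged ligand consumes the dissolved form at 0.805 /s, against a crystal-growth coefficient of 1.1 /s. The dissolved level that balances these, with the charges as they stand, is 5.93 mM, above solubility, so north should lose more to the second exchange than the sum says. The feed in south-west should hold ligand near 0.748 mM, less than the charge, so I rank south-west above north, without a figure. In east, the feed against full ligand first holds starting complex near 1.53 mM, below the crossing level, so no crystals are expected at first.

The forecast names south-west, with 3.2% in east, 3.9% in north-east, 31% in north and 40% in south-west, holding that “feeding the ligand slowly into excess starting complex pins the dissolved intermediate near 2 mM”.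

| Flask | Complex with one exchanged | Of it, crystals |
|---|---|---|
| east | 3.53% | 0% |
| north-east | 3.55% | 0% |
| north | 31.0% | 27.0% |
| south-west | 40.9% | 36.9% |

South-west ends highest, at 40.9%. Its starting complex stands at 44.6% of the charge at the end, with complex with two exchanged at 14.6%. The crossing level turns that remainder into 14.3% of the charge as complex with two exchanged. In north, the remainder of 49.5% gives 12.4% by the same sum, and the flask holds more than that, at 19.5%.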